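Ring A (C1, C10–C14; briarane numbering) is built by stitching ethylene between two carbons that sit 1,4 on that ring: the carbinol carbon C14 and C11, the carbon of the exocyclic C11=C20 methylene. A 4-alkynal, with the aldehyde (C14) on quaternary C1 and a terminal alkyne (C11≡C20) on C10, undergoes a rhodium-catalysed hydroacylative [4+2] annulation with ethylene. This forges C11–C12 and C13–C14 in one operation and delivers the methylene and a C14 ketone directly. C1 and C10 come from a dianionic Ireland–Claisen rearrangement relayed from C2, the lactone from a SmI2 Reformatsky closure, and ring B from a Nozaki–Hiyama–Kishi cyclisation at C4–C5.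

Key step: step 14

Remark: atoms carry briarane numbers: ring A = C1, C10, C11, C12, C13, C14; ring B (ten-membered) = C1 to C10; lactone = C7, C8, C17, C19 and O; C15 = methyl on C1, C16 = ester carbon on C5, C18 = methyl on C17, C20 = exocyclic methylene carbon. Compounds 5, 6 and 30 and the reagents named under the steps are taken as catalogue chemicals. TBS = tert-butyldimethylsilyl, TBDPS = tert-butyldiphenylsilyl, TES = triethylsilyl, MOM = methoxymethyl.

Step 1
Reactants: 1 ethyl (Z)-3-iodoprop-2-enoate; 2 ethynyl(trimethyl)silane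
Product: 3 ethyl (Z)-5-(trimethylsilyl)pent-2-en-4-ynoate
Conditions: PdCl2(PPh3)2 (2 mol %), CuI (4 mol %), i-Pr2NH, THF, 0 °C to rt
Reagents that add atoms: none
Why: Sonogashira coupling of the activated β-iodoacrylate with the terminal alkyne proceeds under mild copper and palladium co-catalysis with retention of the Z geometry, and no stereocentre is formed.

Step 2
Reactants: 3 ethyl (Z)-5-(trimethylsilyl)pent-2-en-4-ynoate
Product: 4 (Z)-5-(trimethylsilyl)pent-2-en-4-yn-1-ol
Conditions: i-Bu2AlH (2.2 equiv), CH2Cl2, −78 °C; aqueous potassium sodium tartrate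
Reagents that add atoms: none
Why: i-Bu2AlH reduces the conjugated ester to the allylic alcohol by 1,2-hydride delivery at low temperature without touching the silylalkyne or isomerising the Z alkene (ester reduction).

Step 3
Reactants: 5 (R)-4-benzyl-3-propanoyl-1,3-thiazolidine-2-thione; 6 3-[(tert-butyldiphenylsilyl)oxy]propanal
Product: 7 syn-aldol adduct, (R)-4-benzyl-3-[(2R,3S)-5-(TBDPS-oxy)-3-hydroxy-2-methylpentanoyl]-1,3-thiazolidine-2-thione
Conditions: TiCl4 (1.05 equiv), i-Pr2NEt (1.1 equiv), N-methyl-2-pyrrolidone (1.0 equiv), CH2Cl2, 0 °C; then 6, 0 °C; aqueous NH4Cl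
Reagents that add atoms: none
Why: in this titanium-mediated thiazolidinethione propionate aldol the chlorotitanium Z-enolate of the (R)-auxiliary reacts through a non-chelated Zimmerman–Traxler chair to give the Evans-type syn adduct, so the auxiliary sets the C2 carbinol as S (the α-methyl centre is sacrificial and is erased in step 5).

Step 4
Reactants: 7 syn-aldol adduct; 4 (Z)-5-(trimethylsilyl)pent-2-en-4-yn-1-ol
Product: 8 (Z)-5-(trimethylsilyl)pent-2-en-4-yn-1-yl (2R,3S)-5-(TBDPS-oxy)-3-hydroxy-2-methylpentanoate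
Conditions: 4 (1.5 equiv), DMAP (0.2 equiv), CH2Cl2, rt
Reagents that add atoms: none
Why: N-acylthiazolidinethiones are active amides that undergo DMAP-catalysed alcoholysis with a primary alcohol, which releases the auxiliary and leaves the free β-hydroxyl and both stereocentres untouched (acyl transfer).

Step 5
Reactants: 8 enynyl β-hydroxy ester
Product: 9 Claisen acid (C14 carboxylic acid on quaternary C1; C2 hydroxyl; vinyl C9=C8 and silylethynyl C11≡C20 on C10)
Conditions: LiN(i-Pr)2 (2.4 equiv), THF, −78 °C to rt, 12 h; 1 M HCl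
Reagents that add atoms: none
Why: in this dianionic Ireland–Claisen rearrangement the lithium alkoxide–enolate chelate fixes the enolate geometry (allyl oxygen cis to methyl) and lets the allyl unit reach C1 only on the face anti to the C3 chain of the C2 stereocentre, while the chair transition state of the Z alkene, with the slim alkynyl group axial, sets C10, so that C1 and C10 are both relayed from C2.

Step 6
Reactants: 9 Claisen acid
Product: 11 O2-TBS acid bearing a terminal alkyne, via bis-silylated silyl ester 10 (not isolated)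
Conditions: TBSOTf (2.5 equiv), 2,6-lutidine (4 equiv), CH2Cl2, 0 °C; then K2CO3, MeOH/THF/H2O, rt; 1 M HCl to pH 4
Reagents that add atoms: tert-butyldimethylsilyl trifluoromethanesulfonate, CC(C)(C)[Si](C)(C)OS(=O)(=O)C(F)(F)F
Why: the silyl triflate silylates the hindered C2 hydroxyl together with the carboxylic acid, and the carbonate methanolysis then cleaves only the labile silyl ester and the alkynyl C–Si bond while the secondary TBS and primary TBDPS ethers persist (silylation then selective desilylation).

Step 7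
Reactants: 11 O2-TBS acid
Product: 13 Weinreb amide of 11, via acid chloride 12 (not isolated)
Conditions: 1-chloro-N,N,2-trimethylprop-1-en-1-amine (1.3 equiv), CH2Cl2, 0 °C; then MeNH(OMe)·HCl (2 equiv), pyridine (5 equiv), 0 °C to rt
Reagents that add atoms: N,O-dimethylhydroxylamine hydrochloride, CNOC.Cl
Why: the neutral chloroenamine (Ghosez reagent) converts the hindered α-quaternary acid into its acid chloride without harming the silyl ethers, and the chloride is then captured by N,O-dimethylhydroxylamine to give the Weinreb amide (acyl substitution).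

Step 8
Reactants: 13 Weinreb amide
Product: 15 C9 aldehyde, via ozonide 14 (not isolated)
Conditions: O3, CH2Cl2, −78 °C (to first excess); then PPh3 (1.5 equiv), −78 °C to rt
Reagents that add atoms: ozone, [O-][O+]=O
Why: ozone cleaves the monosubstituted alkene much faster than the terminal alkyne, and reduction of the ozonide with PPh3 under neutral, cold conditions delivers the aldehyde without epimerising the propargylic C10 centre (ozonolysis).

Step 9
Reactants: 15 C9 aldehyde
Product: 17 C9-hydroxy C8-methoxymethoxy homoallylic alcohol (vinyl = C7=C6), via O9-borinate 16 (not isolated)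
Conditions: allyl methoxymethyl ether, s-BuLi, THF, −78 °C; (+)-Ipc2BOMe; BF3·OEt2; then 15, −78 °C, 4 h; NaOH, H2O2, 0 °C to rt
Reagents that add atoms: allyl methoxymethyl ether, C=CCOCOC, delivered as (Z)-[3-(methoxymethoxy)prop-2-en-1-yl]diisopinocampheylborane, COCO/C=C\CB([C@H]1C[C@H]2C[C@@H]([C@@H]1C)C2(C)C)[C@H]1C[C@H]2C[C@@H]([C@@H]1C)C2(C)C
Why: Brown (Z)-γ-alkoxyallylboration through a closed chair transition state gives the syn C9-hydroxy C8-alkoxy pair, and the reagent derived from (+)-Ipc2BOMe attacks the Re face of the aldehyde, which is also the face favoured by the anti-Felkin preference that Z-γ-substituted allylboron reagents show with α-branched aldehydes (quaternary C1 anti to the incoming carbon), so C9 and the temporary C8 centre are set in a matched case.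

Step 10
Reactants: 17 homoallylic alcohol
Product: 18 O9-TBS ether of 17
Conditions: TBSOTf (1.5 equiv), 2,6-lutidine, CH2Cl2, −78 to 0 °C
Reagents that add atoms: tert-butyldimethylsilyl trifluoromethanesulfonate, CC(C)(C)[Si](C)(C)OS(=O)(=O)C(F)(F)F
Why: silyl triflate with a hindered base silylates the hindered secondary C9 hydroxyl cleanly, giving a bulky non-chelating group that is needed for step 18 (silyl ether formation).

Step 11
Reactants: 18 O9-TBS ether
Product: 19 C6,C7-diol
Conditions: K2OsO4·2H2O (2 mol %), N-methylmorpholine N-oxide (1.5 equiv), acetone/H2O (5:1), 0 °C to rt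
Reagents that add atoms: N-methylmorpholine N-oxide, C[N+]1([O-])CCOCC1; water, O
Why: in this Upjohn dihydroxylation the osmium reagent adds to the vinyl group anti to the allylic C8 oxygen in the hydrogen-eclipsed conformer (the empirical rule for allylic ethers), which places the new C7 hydroxyl anti to the C8 ether and so relays the C7 configuration of the target from C8, while the alkyne reacts far more slowly.

Step 12
Reactants: 19 C6,C7-diol
Product: 20 O6-TES ether
Conditions: TESCl (1.05 equiv), imidazole (2 equiv), CH2Cl2, −78 to −20 °C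
Reagents that add atoms: chlorotriethylsilane, CC[Si](Cl)(CC)CC
Why: the primary C6 hydroxyl is silylated much faster than the flanked secondary C7 hydroxyl at low temperature (selective silylation).

Step 13
Reactants: 20 O6-TES ether
Product: 21 4-alkynal (C14 aldehyde on C1, ethynyl C11≡C20 on C10)
Conditions: i-Bu2AlH (3 equiv), THF, −78 °C; aqueous potassium sodium tartrate
Reagents that add atoms: none
Why: i-Bu2AlH adds once to the Weinreb amide to give a chelated tetrahedral aluminate that collapses to the aldehyde only on work-up, and the aldehyde has no α-hydrogen so C1 cannot epimerise (Weinreb amide reduction).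

Step 14
Reactants: 21 4-alkynal
Product: 22 ring A ketone (4-methylenecyclohexanone: C14 ketone, C11=C20 methylene)
Conditions: [Rh(cod)2]BF4 (10 mol %), dppe (10 mol %), H2 (1 bar, 10 min, then purged), ethylene (5 bar), acetone, 40 °C
Reagents that add atoms: ethylene, C=C
Why: Proposed new method: oxidative addition of the C14–H bond of the aldehyde to the cationic rhodium–dppe fragment gives an acyl rhodium hydride, cis-hydrometalation of the tethered C11≡C20 alkyne (hydrogen to C20, rhodium to C11) gives a five-membered acyl(alkenyl)rhodacycle, ethylene inserts into it, and C–C reductive elimination releases the 4-methylenecyclohexanone with the C11–C12 and C13–C14 bonds formed. The closest known reaction type is the rhodium-catalysed [4+2] annulation of 4-alkynals with alkynes or acrylamides through the same rhodacycle; ethylene has not been shown as the two-carbon partner, although it is the best olefin for intermolecular hydroacylation. Ring A closes as a formal [4+2] annulation, the last bond by reductive elimination from a seven-membered rhodacycle. No stereocentre is created: C11 and C14 become trigonal and C1 and C10 are untouched, C1 having no hydrogen that could be lost. The step needs chemoselectivity for ethylene insertion over reductive elimination to the alkylidenecyclobutanone, over trans-hydroacylation to a cyclopentenone, over simple hydroacylation of ethylene and over decarbonylation; the quaternary C1 (gem-disubstitution that favours the rhodacycle), the chelating bisphosphine and several bar of ethylene are meant to secure it.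

Step 15
Reactants: 22 ring A ketone
Product: 23 O7 2-bromopropanoate (epimers at the CHBr carbon)
Conditions: 2-bromopropanoyl bromide (1.5 equiv), pyridine (3 equiv), CH2Cl2, 0 °C
Reagents that add atoms: 2-bromopropanoyl bromide, CC(Br)C(Br)=O
Why: acylation of the only free hydroxyl with the acid bromide and pyridine installs the Reformatsky precursor, and the bromine-bearing carbon can be used as an epimer mixture because it becomes an enolate carbon in step 18 (esterification).

Step 16
Reactants: 23 O7 2-bromopropanoate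
Product: 24 C8 alcohol
Conditions: Me2BBr (2.5 equiv), CH2Cl2, −78 °C; then saturated NaHCO3/THF
Reagents that add atoms: none
Why: Me2BBr cleaves the methoxymethyl acetal at −78 °C by boron-assisted acetal opening and hydrolysis of the bromomethyl ether, a reaction that is much faster than attack on silyl ethers, esters or the ketone (selective acetal cleavage).

Step 17
Reactants: 24 C8 alcohol
Product: 25 C8 ketone
Conditions: Dess–Martin periodinane (1.5 equiv), CH2Cl2, 0 °C to rt
Reagents that add atoms: none
Why: Dess–Martin oxidation converts the secondary C8 alcohol into the ketone under neutral conditions that do not enolise the C7 or C9 α-centres, removing the temporary C8 stereocentre.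

Step 18
Reactants: 25 C8 ketone
Product: 26 β-hydroxy-γ-lactone (O7–C19 lactone, tertiary C8 hydroxyl, C17 methyl)
Conditions: SmI2 (2.5 equiv), THF, −78 °C, 30 min; pH 7 buffer
Reagents that add atoms: none
Why: in this SmI2 intramolecular Reformatsky reaction two-electron reduction of the C–Br bond gives a samarium enolate that adds to the C8 ketone in a five-membered ring closure, in which the tether from O7 forces the bulky C9 branch trans to C6 on the new lactone (the polar Felkin–Anh preference of the non-chelating C9 silyloxy group points the same way) and the C17 methyl settles anti to the C9 branch, cis to the new hydroxyl, which is also the equilibrium arrangement of this epimerisable centre.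

Step 19
Reactants: 26 β-hydroxy-γ-lactone
Product: 27 C14 alcohol
Conditions: LiBH(s-Bu)3 (L-Selectride, 2.5 equiv), THF, −78 °C; then H2O
Reagents that add atoms: none
Why: the bulky hydride LiBH(s-Bu)3 attacks the ring A ketone along the equatorial trajectory of the chair that keeps the C2 and C9 chains equatorial and the C15 methyl axial, giving the axial C14 alcohol trans to the methyl, and the lactone is inert at −78 °C (substrate-controlled ketone reduction).

Step 20
Reactants: 27 C14 alcohol
Product: 28 C14 acetate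
Conditions: Ac2O (3 equiv), DMAP (0.2 equiv), pyridine, CH2Cl2, rt
Reagents that add atoms: acetic anhydride, CC(=O)OC(C)=O
Why: DMAP-catalysed acetylation esterifies the secondary C14 alcohol while the hindered tertiary C8 hydroxyl does not react at room temperature, and this acetate blocks lactol formation with the later C4 aldehyde.

Step 21
Reactants: 28 C14 acetate
Product: 29 C6 aldehyde
Conditions: (COCl)2 (4 equiv), DMSO (8 equiv), CH2Cl2, −78 to −30 °C; then Et3N (12 equiv), −78 to 0 °C
Reagents that add atoms: none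
Why: under Swern conditions the activated sulfoxide attacks the primary triethylsilyl ether directly, so that it is unmasked and oxidised to the aldehyde in one operation while secondary TBS, primary TBDPS and acetate groups are untouched, and the cold amine quench limits epimerisation at C7.

Step 22
Reactants: 30 methyl 2-[bis(2,2,2-trifluoroethoxy)phosphoryl]acetate
Product: 31 methyl 2-[bis(2,2,2-trifluoroethoxy)phosphoryl]-2-bromoacetate
Conditions: NaH (1.0 equiv), THF, 0 °C; then N-bromosuccinimide (1.0 equiv), −78 to 0 °C; 0.5 M HCl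
Reagents that add atoms: N-bromosuccinimide, O=C1CCC(=O)N1Br
Why: the sodium carbanion of the phosphonoacetate is brominated at carbon by N-bromosuccinimide, and one equivalent of each at low temperature limits dibromination (electrophilic α-halogenation).

Step 23
Reactants: 29 C6 aldehyde; 31 bromophosphonoacetate
Product: 32 (E)-α-bromoacrylate (C5 bromide, C16 methyl ester cis to C7)
Conditions: 31 (1.3 equiv), t-BuOK (1.25 equiv), 18-crown-6 (2 equiv), THF, −78 °C; then 29, −78 °C
Reagents that add atoms: none
Why: this Horner–Wadsworth–Emmons olefination with the bis(trifluoroethyl) bromophosphonoacetate of the Still–Gennari type is kinetically controlled and E-selective, which places the ester cis to C7 and the bromine trans to it, the geometry that the C5=C6 bond of the target needs.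

Step 24
Reactants: 32 (E)-α-bromoacrylate
Product: 33 tetraol (free hydroxyls at C2, C4, C8, C9)
Conditions: HF·pyridine (excess), pyridine, THF, 0 °C to rt
Reagents that add atoms: none
Why: excess HF·pyridine cleaves the two secondary TBS ethers and the primary TBDPS ether by fluoride-driven Si–O cleavage under weakly acidic conditions that leave the acetate, the lactone, the bromoacrylate and the exocyclic alkene intact (global desilylation).

Step 25
Reactants: 33 tetraol
Product: 34 C4 aldehyde
Conditions: TEMPO (0.2 equiv), PhI(OAc)2 (1.2 equiv), CH2Cl2, rt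
Reagents that add atoms: none
Why: the oxoammonium salt generated from TEMPO and PhI(OAc)2 oxidises the primary C4 alcohol far faster than the hindered secondary and tertiary alcohols and stops at the aldehyde, and the β-hydroxy aldehyde cannot form a stable lactol because C14 is acetylated (chemoselective alcohol oxidation).

Step 26
Reactants: 34 C4 aldehyde
Product: 35 ring B triol (2,4,9-tri-O-deacetyl target)
Conditions: CrCl2 (10 equiv), NiCl2 (0.2 equiv), DMSO/THF (3:1), 2 mM, rt
Reagents that add atoms: none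
Why: in this Nozaki–Hiyama–Kishi cyclisation nickel inserts into the C5–Br bond, transmetalation gives an alkenylchromium species that adds only to the aldehyde with retention of the alkene geometry, free hydroxyls are tolerated, high dilution favours closure of the ten-membered ring B, and the new C4 carbinol is set under macrocyclic control with the C4 oxygen on the outside of the forming ring, syn to the C2 hydroxyl.

Step 27
Reactants: 35 ring B triol
Product: 36 target CNP0209369.3
Conditions: Ac2O (10 equiv), pyridine, DMAP (0.1 equiv), CH2Cl2, 0 °C to rt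
Reagents that add atoms: acetic anhydride, CC(=O)OC(C)=O
Why: acetic anhydride with pyridine and a little DMAP acetylates the three secondary hydroxyls at C2, C4 and C9 while the hindered tertiary C8 hydroxyl stays free, which gives the target (esterification).

Compound list
1 | ethyl (Z)-3-iodoprop-2-enoate | CCOC(=O)/C=C\I | starting material
2 | ethynyl(trimethyl)silane | C#C[Si](C)(C)C | starting material
3 | ethyl (Z)-5-(trimethylsilyl)pent-2-en-4-ynoate | CCOC(=O)/C=C\C#C[Si](C)(C)C | intermediate
4 | (Z)-5-(trimethylsilyl)pent-2-en-4-yn-1-ol | OC/C=C\C#C[Si](C)(C)C | intermediate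
5 | (R)-4-benzyl-3-propanoyl-1,3-thiazolidine-2-thione | CCC(=O)N1[C@H](Cc2ccccc2)CSC1=S | starting material
6 | 3-[(tert-butyldiphenylsilyl)oxy]propanal | O=CCCO[Si](c1ccccc1)(c1ccccc1)C(C)(C)C | starting material
7 | syn-aldol adduct, (R)-4-benzyl-3-[(2R,3S)-5-(TBDPS-oxy)-3-hydroxy-2-methylpentanoyl]-1,3-thiazolidine-2-thione | O=C(N1[C@H](Cc2ccccc2)CSC1=S)[C@H](C)[C@@H](O)CCO[Si](c1ccccc1)(c1ccccc1)C(C)(C)C | intermediate
8 | (Z)-5-(trimethylsilyl)pent-2-en-4-yn-1-yl (2R,3S)-5-(TBDPS-oxy)-3-hydroxy-2-methylpentanoate | C[Si](C)(C)C#C/C=C\COC(=O)[C@H](C)[C@@H](O)CCO[Si](c1ccccc1)(c1ccccc1)C(C)(C)C | intermediate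
9 | Claisen acid: 2-[(1S)-3-(TBDPS-oxy)-1-hydroxypropyl]-3-ethenyl-2-methyl-5-(trimethylsilyl)pent-4-ynoic acid, C1 (quaternary) and C10 configured as in the target | OC(=O)[C@](C)([C@@H](O)CCO[Si](c1ccccc1)(c1ccccc1)C(C)(C)C)[C@@H](C=C)C#C[Si](C)(C)C | intermediate
10 | TBS ester of 9 with the C2 hydroxyl as TBS ether | CC(C)(C)[Si](C)(C)OC(=O)[C@](C)([C@@H](O[Si](C)(C)C(C)(C)C)CCO[Si](c1ccccc1)(c1ccccc1)C(C)(C)C)[C@@H](C=C)C#C[Si](C)(C)C | intermediate
11 | O2-TBS acid with terminal alkyne (C–SiMe3 cleaved) | OC(=O)[C@](C)([C@@H](O[Si](C)(C)C(C)(C)C)CCO[Si](c1ccccc1)(c1ccccc1)C(C)(C)C)[C@@H](C=C)C#C | intermediate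
12 | acid chloride of 11 | ClC(=O)[C@](C)([C@@H](O[Si](C)(C)C(C)(C)C)CCO[Si](c1ccccc1)(c1ccccc1)C(C)(C)C)[C@@H](C=C)C#C | intermediate
13 | N-methoxy-N-methylamide (Weinreb amide) of 11 | CON(C)C(=O)[C@](C)([C@@H](O[Si](C)(C)C(C)(C)C)CCO[Si](c1ccccc1)(c1ccccc1)C(C)(C)C)[C@@H](C=C)C#C | intermediate
14 | ozonide (1,2,4-trioxolane) of the vinyl group of 13 | CON(C)C(=O)[C@](C)([C@@H](O[Si](C)(C)C(C)(C)C)CCO[Si](c1ccccc1)(c1ccccc1)C(C)(C)C)[C@@H](C1OCOO1)C#C | intermediate
15 | C9 aldehyde: Weinreb amide with formyl (C9) and ethynyl (C11≡C20) on C10 | CON(C)C(=O)[C@](C)([C@@H](O[Si](C)(C)C(C)(C)C)CCO[Si](c1ccccc1)(c1ccccc1)C(C)(C)C)[C@@H](C=O)C#C | intermediate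
16 | O9-bis(isopinocampheyl)borinate of 17 | CON(C)C(=O)[C@](C)([C@@H](O[Si](C)(C)C(C)(C)C)CCO[Si](c1ccccc1)(c1ccccc1)C(C)(C)C)[C@@H]([C@H](OB([C@H]1C[C@H]2C[C@@H]([C@@H]1C)C2(C)C)[C@H]1C[C@H]2C[C@@H]([C@@H]1C)C2(C)C)[C@@H](OCOC)C=C)C#C | intermediate
17 | homoallylic alcohol: C9 hydroxyl and C8 MOM ether syn, vinyl C7=C6 | CON(C)C(=O)[C@](C)([C@@H](O[Si](C)(C)C(C)(C)C)CCO[Si](c1ccccc1)(c1ccccc1)C(C)(C)C)[C@@H]([C@H](O)[C@@H](OCOC)C=C)C#C | intermediate
18 | O9-TBS ether of 17 | CON(C)C(=O)[C@](C)([C@@H](O[Si](C)(C)C(C)(C)C)CCO[Si](c1ccccc1)(c1ccccc1)C(C)(C)C)[C@@H]([C@H](O[Si](C)(C)C(C)(C)C)[C@@H](OCOC)C=C)C#C | intermediate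
19 | C6,C7-diol of 18 (C7 hydroxyl anti to the C8 ether) | CON(C)C(=O)[C@](C)([C@@H](O[Si](C)(C)C(C)(C)C)CCO[Si](c1ccccc1)(c1ccccc1)C(C)(C)C)[C@@H]([C@H](O[Si](C)(C)C(C)(C)C)[C@@H](OCOC)[C@@H](O)CO)C#C | intermediate
20 | O6-TES ether of 19 | CON(C)C(=O)[C@](C)([C@@H](O[Si](C)(C)C(C)(C)C)CCO[Si](c1ccccc1)(c1ccccc1)C(C)(C)C)[C@@H]([C@H](O[Si](C)(C)C(C)(C)C)[C@@H](OCOC)[C@@H](O)CO[Si](CC)(CC)CC)C#C | intermediate
21 | 4-alkynal: C14 aldehyde on quaternary C1, ethynyl on C10, free C7 hydroxyl | O=C[C@](C)([C@@H](O[Si](C)(C)C(C)(C)C)CCO[Si](c1ccccc1)(c1ccccc1)C(C)(C)C)[C@@H]([C@H](O[Si](C)(C)C(C)(C)C)[C@@H](OCOC)[C@@H](O)CO[Si](CC)(CC)CC)C#C | intermediate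
22 | ring A ketone: 4-methylenecyclohexanone with C14 ketone and C11=C20 methylene, side chains on C1 and C10 | C=C1CCC(=O)[C@](C)([C@@H](O[Si](C)(C)C(C)(C)C)CCO[Si](c2ccccc2)(c2ccccc2)C(C)(C)C)[C@H]1[C@H](O[Si](C)(C)C(C)(C)C)[C@@H](OCOC)[C@@H](O)CO[Si](CC)(CC)CC | intermediate
23 | O7 2-bromopropanoate of 22 (both epimers at CHBr) | C=C1CCC(=O)[C@](C)([C@@H](O[Si](C)(C)C(C)(C)C)CCO[Si](c2ccccc2)(c2ccccc2)C(C)(C)C)[C@H]1[C@H](O[Si](C)(C)C(C)(C)C)[C@@H](OCOC)[C@@H](OC(=O)C(C)Br)CO[Si](CC)(CC)CC | intermediate
24 | C8 alcohol (MOM removed) | C=C1CCC(=O)[C@](C)([C@@H](O[Si](C)(C)C(C)(C)C)CCO[Si](c2ccccc2)(c2ccccc2)C(C)(C)C)[C@H]1[C@H](O[Si](C)(C)C(C)(C)C)[C@@H](O)[C@@H](OC(=O)C(C)Br)CO[Si](CC)(CC)CC | intermediate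
25 | C8 ketone | C=C1CCC(=O)[C@](C)([C@@H](O[Si](C)(C)C(C)(C)C)CCO[Si](c2ccccc2)(c2ccccc2)C(C)(C)C)[C@H]1[C@H](O[Si](C)(C)C(C)(C)C)C(=O)[C@@H](OC(=O)C(C)Br)CO[Si](CC)(CC)CC | intermediate
26 | β-hydroxy-γ-lactone (O7–C19 lactone, tertiary C8 hydroxyl, C17 methyl cis to it), C14 ketone | C=C1CCC(=O)[C@](C)([C@@H](O[Si](C)(C)C(C)(C)C)CCO[Si](c2ccccc2)(c2ccccc2)C(C)(C)C)[C@H]1[C@H](O[Si](C)(C)C(C)(C)C)[C@]1(O)[C@@H](C)C(=O)O[C@H]1CO[Si](CC)(CC)CC | intermediate
27 | C14 alcohol (axial, trans to the C15 methyl) | C=C1CC[C@H](O)[C@](C)([C@@H](O[Si](C)(C)C(C)(C)C)CCO[Si](c2ccccc2)(c2ccccc2)C(C)(C)C)[C@H]1[C@H](O[Si](C)(C)C(C)(C)C)[C@]1(O)[C@@H](C)C(=O)O[C@H]1CO[Si](CC)(CC)CC | intermediate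
28 | C14 acetate | C=C1CC[C@H](OC(C)=O)[C@](C)([C@@H](O[Si](C)(C)C(C)(C)C)CCO[Si](c2ccccc2)(c2ccccc2)C(C)(C)C)[C@H]1[C@H](O[Si](C)(C)C(C)(C)C)[C@]1(O)[C@@H](C)C(=O)O[C@H]1CO[Si](CC)(CC)CC | intermediate
29 | C6 aldehyde on the lactone carbon C7 | C=C1CC[C@H](OC(C)=O)[C@](C)([C@@H](O[Si](C)(C)C(C)(C)C)CCO[Si](c2ccccc2)(c2ccccc2)C(C)(C)C)[C@H]1[C@H](O[Si](C)(C)C(C)(C)C)[C@]1(O)[C@@H](C)C(=O)O[C@H]1C=O | intermediate
30 | methyl 2-[bis(2,2,2-trifluoroethoxy)phosphoryl]acetate | COC(=O)CP(=O)(OCC(F)(F)F)OCC(F)(F)F | starting material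
31 | methyl 2-[bis(2,2,2-trifluoroethoxy)phosphoryl]-2-bromoacetate | COC(=O)C(Br)P(=O)(OCC(F)(F)F)OCC(F)(F)F | intermediate
32 | (E)-α-bromoacrylate: C6=C5(Br)CO2Me on C7, ester cis to C7 | C=C1CC[C@H](OC(C)=O)[C@](C)([C@@H](O[Si](C)(C)C(C)(C)C)CCO[Si](c2ccccc2)(c2ccccc2)C(C)(C)C)[C@H]1[C@H](O[Si](C)(C)C(C)(C)C)[C@]1(O)[C@@H](C)C(=O)O[C@H]1/C=C(\C(=O)OC)Br | intermediate
33 | tetraol (C2, C4, C8, C9 hydroxyls; C14 acetate) | C=C1CC[C@H](OC(C)=O)[C@](C)([C@@H](O)CCO)[C@H]1[C@H](O)[C@]1(O)[C@@H](C)C(=O)O[C@H]1/C=C(\C(=O)OC)Br | intermediate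
34 | C4 aldehyde | C=C1CC[C@H](OC(C)=O)[C@](C)([C@@H](O)CC=O)[C@H]1[C@H](O)[C@]1(O)[C@@H](C)C(=O)O[C@H]1/C=C(\C(=O)OC)Br | intermediate
35 | ring B triol: 2,4,9-tri-O-deacetyl target (C14 acetate, free C2, C4, C8, C9 hydroxyls) | C=C1CC[C@H](OC(C)=O)[C@]2(C)[C@@H](O)C[C@@H](O)/C(C(=O)OC)=C/[C@@H]3OC(=O)[C@H](C)[C@@]3(O)[C@@H](O)[C@@H]12 | intermediate
36 | CNP0209369.3: briarane 2,4,9,14-tetraacetate with 8-hydroxy-7,19-lactone, C16 methyl ester and C11=C20 methylene | C=C1CC[C@H](OC(C)=O)[C@]2(C)[C@@H](OC(C)=O)C[C@@H](OC(C)=O)/C(C(=O)OC)=C/[C@@H]3OC(=O)[C@H](C)[C@@]3(O)[C@@H](OC(C)=O)[C@@H]12 | target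

Total step count: 27. Longest linear sequence: 25 steps (steps 1, 2, 4–21 and 23–27, from 1 and 2 to 36).

Steps most likely to fail

Step 14 (Proposed new method). Ethylene insertion may lose to reductive elimination from the five-membered rhodacycle, to trans-hydroacylation giving a cyclopentenone, to simple hydroacylation of ethylene giving the ethyl ketone, or to decarbonylation. The fallback makes the two bonds one after the other with known chemistry and sets out from 21. Addition of CH2=CHMgBr (THF, −78 °C) forms the C13–C14 bond and gives the allylic alcohol F1. MnO2 oxidises only this allylic carbinol, leaving the C7 hydroxyl, to give the vinyl ketone F2. Conjugate addition of PhSeH (catalytic Et3N) gives the β-phenylselanyl ketone F3. Bu3SnH/AIBN (benzene, 80 °C, slow addition) then generates the primary C12 radical, which closes ring A by 6-exo-dig cyclisation onto C11 of the alkyne; hydrogen transfer to the vinyl radical gives the methylene, and the route is rejoined at 22.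

Step 18. Reductive cleavage of the C7–O bond of the α-acyloxy ketone by SmI2 may compete with reduction of the C–Br bond, and control at C17 may be incomplete. The fallback replaces the Reformatsky closure by a copper hydride reductive aldol cyclisation and sets out from 22. Acryloyl chloride and i-Pr2NEt give the O7 acrylate F4; Me2BBr (−78 °C) removes the methoxymethyl group to give the C8 alcohol F5; Dess–Martin oxidation gives the keto acrylate F6. Cu(OAc)2·H2O (5 mol %), dppf and 1,1,3,3-tetramethyldisiloxane (THF, rt) then reduce the acrylate in conjugate fashion to a Z-copper enolate, which adds to the C8 ketone through a chair-like transition state with the new methyl cis to the hydroxyl, and the route is rejoined at 26.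

Step 26. Facial selectivity at C4 may be poor in the ring closure, since open-chain 1,3-induction from C2 favours the 2,4-anti diol, and slow closure gives the organochromium species time to be protonated. The fallback corrects C4 by hydroxyl-directed reduction and sets out from 35 obtained as a C4 epimer mixture. MnO2 oxidises only the allylic C4 alcohol to the cross-conjugated enone F7. Narasaka–Prasad reduction (Et2BOMe, NaBH4, THF/MeOH, −78 °C) then delivers hydride through the boron chelate with the C2 hydroxyl to give the 2,4-syn diol, and the route is rejoined at 35.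

Further compounds
F1 | step 14 | C14 allylic alcohol from vinyl addition to 21 (C14 epimers) | C=CC(O)[C@](C)([C@@H](O[Si](C)(C)C(C)(C)C)CCO[Si](c1ccccc1)(c1ccccc1)C(C)(C)C)[C@@H]([C@H](O[Si](C)(C)C(C)(C)C)[C@@H](OCOC)[C@@H](O)CO[Si](CC)(CC)CC)C#C
F2 | step 14 | vinyl ketone (C14 ketone, C13=C12) | C=CC(=O)[C@](C)([C@@H](O[Si](C)(C)C(C)(C)C)CCO[Si](c1ccccc1)(c1ccccc1)C(C)(C)C)[C@@H]([C@H](O[Si](C)(C)C(C)(C)C)[C@@H](OCOC)[C@@H](O)CO[Si](CC)(CC)CC)C#C
F3 | step 14 | β-phenylselanyl ketone (PhSe on C12) | O=C(CC[Se]c1ccccc1)[C@](C)([C@@H](O[Si](C)(C)C(C)(C)C)CCO[Si](c1ccccc1)(c1ccccc1)C(C)(C)C)[C@@H]([C@H](O[Si](C)(C)C(C)(C)C)[C@@H](OCOC)[C@@H](O)CO[Si](CC)(CC)CC)C#C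
F4 | step 18 | O7 acrylate of 22 | C=C1CCC(=O)[C@](C)([C@@H](O[Si](C)(C)C(C)(C)C)CCO[Si](c2ccccc2)(c2ccccc2)C(C)(C)C)[C@H]1[C@H](O[Si](C)(C)C(C)(C)C)[C@@H](OCOC)[C@@H](OC(=O)C=C)CO[Si](CC)(CC)CC
F5 | step 18 | C8 alcohol of the O7 acrylate | C=C1CCC(=O)[C@](C)([C@@H](O[Si](C)(C)C(C)(C)C)CCO[Si](c2ccccc2)(c2ccccc2)C(C)(C)C)[C@H]1[C@H](O[Si](C)(C)C(C)(C)C)[C@@H](O)[C@@H](OC(=O)C=C)CO[Si](CC)(CC)CC
F6 | step 18 | C8 keto acrylate | C=C1CCC(=O)[C@](C)([C@@H](O[Si](C)(C)C(C)(C)C)CCO[Si](c2ccccc2)(c2ccccc2)C(C)(C)C)[C@H]1[C@H](O[Si](C)(C)C(C)(C)C)C(=O)[C@@H](OC(=O)C=C)CO[Si](CC)(CC)CC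
F7 | step 26 | C4 enone of 35 | C=C1CC[C@H](OC(C)=O)[C@]2(C)[C@@H](O)CC(=O)/C(C(=O)OC)=C/[C@@H]3OC(=O)[C@H](C)[C@@]3(O)[C@@H](O)[C@@H]12
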